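**Plan**
- Retrosynthetic cuts, last bond first: the depsidone ester C–O and the diaryl ether C–O (separating ring A bromide 31 from spiro phenol 22), then both C–O bonds at the spiro carbon (pyran oxygen and lactone oxygen), then the ring B CH2–furan C–C bond.
- Enabling feature: the 6-methyltetrahydropyran whose anomeric carbon is C3 of the isochromanone is a furyl carbinol in reduced form. The spiro carbon and ring carbons C3', C4', C5' are the four furan carbons, C6' with its methyl and O1' are the 1-hydroxyethyl arm, and the ortho carboxyl of ring B supplies the second oxygen on the spiro carbon.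
- Forward order: methyl orsellinate → 5-hydroxylated, fully protected toluate → benzylic bromide → Negishi union with the furan → step 10 closes pyranone and isochromanone together → ketone removed by reduction and allylic transposition → Ullmann ether to ring A → hydrogenation → seven-membered lactone → ketal removal.
- Stereochemistry: the methyl-bearing carbon is bought as (R)-1-(furan-2-yl)ethanol and no bond to it is ever broken. The spiro centre is set from it under thermodynamic (anomeric) control in step 10.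

Key step: step 10

Assumption: the target is the thermodynamically preferred spiro isomer (lactone oxygen axial on the tetrahydropyran chair, methyl equatorial), so acid-reversible closure at the spiro carbon should deliver it.
Numbering: benzoate locants are used up to 15. From 17 on, ring B carries isochromane locants (C5, C6, C8) and the pyran ring primed locants (O1', spiro C2' = C3, C6' bears methyl). The spiro descriptor changes from R (17–20) to S (21 onward) only because the CIP ranking of its carbon neighbours changes; the geometry is the same throughout.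

**Step 1**
Reactants: 1 methyl orsellinate (methyl 2,4-dihydroxy-6-methylbenzoate)
Product: 2 methyl 4-(benzyloxy)-2-hydroxy-6-methylbenzoate
Conditions: BnBr (1.05 equiv), K2CO3, acetone, reflux
Reagents that add atoms: benzyl bromide, BrCc1ccccc1
Why: Williamson etherification in which only the 4-hydroxyl should react under mild carbonate conditions, because the 2-hydroxyl is hydrogen-bonded to the ester carbonyl and much less nucleophilic.

**Step 2**
Reactants: 2 methyl 4-(benzyloxy)-2-hydroxy-6-methylbenzoate
Product: 4 methyl 4-(benzyloxy)-3,6-dihydroxy-2-methylbenzoate, via aryl potassium sulfate 3 (not isolated)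
Conditions: K2S2O8, NaOH (aq), pyridine, 0 °C to rt; then HCl (aq), Na2SO3, 80 °C
Reagents that add atoms: potassium peroxydisulfate, [K+].[K+].[O-]S(=O)(=O)OOS(=O)(=O)[O-]
Why: Elbs persulfate oxidation, in which the phenoxide of 2 is attacked by peroxydisulfate at its only free para position and acid hydrolysis of sulfate 3 releases the hydroquinone, as in the classical para-hydroxylation of ortho-acyl phenols.

**Step 3**
Reactants: 4 methyl 4-(benzyloxy)-3,6-dihydroxy-2-methylbenzoate
Product: 5 methyl 4-(benzyloxy)-6-hydroxy-3-[(4-methoxybenzyl)oxy]-2-methylbenzoate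
Conditions: 4-methoxybenzyl chloride (1.05 equiv), K2CO3, DMF, rt, under N2
Reagents that add atoms: 4-methoxybenzyl chloride, COc1ccc(CCl)cc1
Why: Williamson etherification that should distinguish the two hydroquinone hydroxyls, since the 6-OH is chelated to the ester while the 3-OH is a free phenol that reacts readily with the activated benzylic chloride.

**Step 4**
Reactants: 5 methyl 4-(benzyloxy)-6-hydroxy-3-[(4-methoxybenzyl)oxy]-2-methylbenzoate
Product: 6 methyl 4,6-bis(benzyloxy)-3-[(4-methoxybenzyl)oxy]-2-methylbenzoate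
Conditions: BnBr, K2CO3, DMF, 60 °C
Reagents that add atoms: benzyl bromide, BrCc1ccccc1
Why: Williamson etherification under more forcing conditions, which alkylates the remaining chelated salicylate-type hydroxyl.

**Step 5**
Reactants: 6 methyl 4,6-bis(benzyloxy)-3-[(4-methoxybenzyl)oxy]-2-methylbenzoate
Product: 8 methyl 4,6-bis(benzyloxy)-2-(bromomethyl)-3-[(4-methoxybenzyl)oxy]benzoate, via lateral benzyllithium 7 (not isolated)
Conditions: LiN(i-Pr)2 (LDA), THF, −78 °C; then cannulated into BrCCl2CCl2Br, THF, −78 °C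
Reagents that add atoms: 1,2-dibromo-1,1,2,2-tetrachloroethane, BrC(Cl)(Cl)C(Cl)(Cl)Br
Why: Lateral lithiation of an ortho-toluate gives the ester-stabilised benzylic anion 7, which is brominated by an electrophilic bromine donor (radical benzylic bromination is ruled out by the electron-rich ring), and inverse addition keeps the anion from alkylating the product.

**Step 6**
Reactants: 9 (R)-1-(furan-2-yl)ethanol
Product: 10 (R)-tert-butyl[1-(furan-2-yl)ethoxy]dimethylsilane
Conditions: TBSCl, imidazole, DMF, rt
Reagents that add atoms: tert-butyldimethylsilyl chloride, CC(C)(C)[Si](C)(C)Cl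
Why: Standard silyl ether formation on a secondary alcohol, which does not touch the stereocentre.

**Step 7**
Reactants: 10 (R)-tert-butyl[1-(furan-2-yl)ethoxy]dimethylsilane; 8 methyl 4,6-bis(benzyloxy)-2-(bromomethyl)-3-[(4-methoxybenzyl)oxy]benzoate
Product: 13 methyl 4,6-bis(benzyloxy)-2-({5-[(1R)-1-(tert-butyldimethylsilyloxy)ethyl]furan-2-yl}methyl)-3-[(4-methoxybenzyl)oxy]benzoate, via furyllithium 11 (not isolated), via furylzinc chloride 12 (not isolated)
Conditions: 10, n-BuLi, THF, −78 to 0 °C; ZnCl2, 0 °C; then 8, Pd(PPh3)4 (cat.), THF, rt to 45 °C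
Reagents that add atoms: none
Why: Negishi coupling, in which the furan is lithiated at its only free α-position (C5), transmetalated to zinc so that the methyl ester is tolerated, and joined to the benzylic bromide under zerovalent palladium catalysis with the carbinol stereocentre as a spectator.

**Step 8**
Reactants: 13 methyl 4,6-bis(benzyloxy)-2-({5-[(1R)-1-(tert-butyldimethylsilyloxy)ethyl]furan-2-yl}methyl)-3-[(4-methoxybenzyl)oxy]benzoate
Product: 14 methyl 4,6-bis(benzyloxy)-2-({5-[(1R)-1-hydroxyethyl]furan-2-yl}methyl)-3-[(4-methoxybenzyl)oxy]benzoate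
Conditions: Bu4NF, THF, rt
Reagents that add atoms: none
Why: Fluoride-mediated desilylation is selective for the silyl ether and leaves the ester, the ethers and the furan alone.

**Step 9**
Reactants: 14 methyl 4,6-bis(benzyloxy)-2-({5-[(1R)-1-hydroxyethyl]furan-2-yl}methyl)-3-[(4-methoxybenzyl)oxy]benzoate
Product: 15 4,6-bis(benzyloxy)-2-({5-[(1R)-1-hydroxyethyl]furan-2-yl}methyl)-3-[(4-methoxybenzyl)oxy]benzoic acid
Conditions: KOH, DMSO/H2O, 80 °C; then HCl (aq) to pH 4, 0 °C
Reagents that add atoms: potassium hydroxide, [K+].[OH-]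
Why: Saponification of a di-ortho-substituted benzoate needs hot hydroxide, conditions under which the aryl ethers, the furan and the secondary alcohol are inert, and careful cold acidification spares the acid-sensitive furyl carbinol.

**Step 10**
Reactants: 15 4,6-bis(benzyloxy)-2-({5-[(1R)-1-hydroxyethyl]furan-2-yl}methyl)-3-[(4-methoxybenzyl)oxy]benzoic acid
Product: 17 (3R,6'R)-6,8-bis(benzyloxy)-5-[(4-methoxybenzyl)oxy]-6'-methylspiro[isochromane-3,2'-pyran]-1,5'(6'H)-dione, via hemiketal acid 16 (not isolated)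
Conditions: mCPBA (1.05 equiv), CH2Cl2, 0 °C; then camphorsulfonic acid (cat.), 4 Å molecular sieves, rt
Reagents that add atoms: 3-chloroperoxybenzoic acid, OOC(=O)c1cccc(Cl)c1
Why: The peracid epoxidises the electron-rich 2,5-dialkylfuran, the epoxide collapses to the cis-enedione, and the carbinol hydroxyl adds to the distal (benzyl-bearing) carbonyl to give hemiketal 16; acid then ionises the hemiketal to a cyclic oxocarbenium ion that the ortho carboxylic acid captures. The closest known reaction type is the Achmatowicz rearrangement with in situ spiroketalisation or spirolactonisation. The pyranone closes by 6-exo-trig attack of the alcohol oxygen on the ketone, and the isochromanone closes by 6-exo-trig attack of the carboxyl oxygen on the oxocarbenium carbon. The methyl-bearing carbon keeps the (R) configuration of 9 because no bond to it is made or broken and no base is present to enolise it, while the spiro carbon is set under thermodynamic control, since reversible ionisation of the acyloxy group should funnel the mixture to the anomer with the lactone oxygen axial (anomeric effect) and trans to the pseudo-equatorial methyl, as in the target. The step needs oxidation of the furan only, which is secured by its much higher nucleophilicity towards the peracid than the ester-deactivated alkoxy arene and the benzyl ethers, by one equivalent of oxidant at 0 °C, and by the absence of free phenols.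

**Step 11**
Reactants: 17 (3R,6'R)-6,8-bis(benzyloxy)-5-[(4-methoxybenzyl)oxy]-6'-methylspiro[isochromane-3,2'-pyran]-1,5'(6'H)-dione
Product: 18 (3R,5'S,6'R)-6,8-bis(benzyloxy)-5'-hydroxy-5-[(4-methoxybenzyl)oxy]-6'-methyl-5',6'-dihydrospiro[isochromane-3,2'-pyran]-1-one
Conditions: NaBH4, CeCl3·7H2O, MeOH/CH2Cl2, −78 °C
Reagents that add atoms: none
Why: Luche reduction should give clean 1,2-reduction of the enone at low temperature without epimerising the α-methyl centre or attacking the lactone; hydride is expected to add anti to the axial acyloxy group to give the alcohol trans to methyl, but this centre is removed in step 12, so either epimer serves.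

**Step 12**
Reactants: 18 (3R,5'S,6'R)-6,8-bis(benzyloxy)-5'-hydroxy-5-[(4-methoxybenzyl)oxy]-6'-methyl-5',6'-dihydrospiro[isochromane-3,2'-pyran]-1-one
Product: 21 (3S,6'R)-6,8-bis(benzyloxy)-5-[(4-methoxybenzyl)oxy]-6'-methyl-3',6'-dihydrospiro[isochromane-3,2'-pyran]-1-one, via allylic sulfonylhydrazine 19 (not isolated), via allylic diazene 20 (not isolated)
Conditions: 2-nitrobenzenesulfonylhydrazide, PPh3, diethyl azodicarboxylate, N-methylmorpholine, THF, −30 °C to rt
Reagents that add atoms: none
Why: Reductive 1,3-transposition of an allylic alcohol, in which Mitsunobu displacement with inversion gives 19, loss of 2-nitrobenzenesulfinic acid on warming gives diazene 20, and retro-ene loss of dinitrogen delivers hydrogen to C3' and moves the alkene to C4'=C5', a sequence established on Achmatowicz-derived pyranols and free of acid or metal that could disturb the spiro acylal.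

**Step 13**
Reactants: 21 (3S,6'R)-6,8-bis(benzyloxy)-5-[(4-methoxybenzyl)oxy]-6'-methyl-3',6'-dihydrospiro[isochromane-3,2'-pyran]-1-one
Product: 22 (3S,6'R)-6,8-bis(benzyloxy)-5-hydroxy-6'-methyl-3',6'-dihydrospiro[isochromane-3,2'-pyran]-1-one
Conditions: DDQ (1.1 equiv), CH2Cl2/pH 7 phosphate buffer, 0 °C
Reagents that add atoms: none
Why: Oxidative cleavage of a 4-methoxybenzyl ether by DDQ in buffered wet dichloromethane leaves benzyl ethers, the alkene and the acylal untouched, and a small excess at 0 °C is used so that the liberated electron-rich phenol is not oxidised further.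

**Step 14**
Reactants: 23 1,3-dibromo-5-methoxybenzene
Product: 25 benzyl 2,6-dibromo-4-methoxybenzoate, via aryllithium 24 (not isolated)
Conditions: LiN(i-Pr)2, THF, −78 °C; then benzyl chloroformate, −78 °C
Reagents that add atoms: benzyl chloroformate, O=C(Cl)OCc1ccccc1
Why: Directed deprotonation, in which the amide base removes the most acidic ring proton (flanked by both bromines) at a temperature where 24 does not lose LiBr, followed by acylation with the chloroformate to give the benzyl ester directly.

**Step 15**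
Reactants: 26 heptan-2-one
Product: 28 (hept-1-en-2-yloxy)trimethylsilane, via lithium enolate 27 (not isolated)
Conditions: LiN(i-Pr)2, THF, −78 °C; then Me3SiCl, −78 °C to rt
Reagents that add atoms: chlorotrimethylsilane, C[Si](C)(C)Cl
Why: Kinetic enolisation of a methyl ketone at −78 °C occurs at the methyl group, and O-silylation of 27 gives the terminal silyl enol ether.

**Step 16**
Reactants: 25 benzyl 2,6-dibromo-4-methoxybenzoate; 28 (hept-1-en-2-yloxy)trimethylsilane
Product: 30 benzyl 2-bromo-4-methoxy-6-(2-oxoheptyl)benzoate, via tin enolate 29 (not isolated)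
Conditions: 25 (3 equiv), Bu3SnF, PdCl2[P(o-tol)3]2 (cat.), toluene, 100 °C
Reagents that add atoms: none
Why: Palladium-catalysed ketone α-arylation of the Stille type, through tin enolate 29 formed in situ from the silyl enol ether, makes the aryl–CH2 bond regiospecifically under neutral conditions, and a threefold excess of the symmetrical dibromide (surplus recovered) holds the reaction at mono-substitution.

**Step 17**
Reactants: 30 benzyl 2-bromo-4-methoxy-6-(2-oxoheptyl)benzoate
Product: 31 benzyl 2-bromo-4-methoxy-6-[(2-pentyl-1,3-dioxolan-2-yl)methyl]benzoate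
Conditions: Me3SiOCH2CH2OSiMe3, Me3SiOTf (cat.), CH2Cl2, −78 to −20 °C; pyridine quench
Reagents that add atoms: 1,2-bis(trimethylsilyloxy)ethane, C[Si](C)(C)OCCO[Si](C)(C)C
Why: Low-temperature silyl-triflate-catalysed ketalisation protects the ketone without the hot protic acid that cyclises 2-(2-oxoalkyl)benzoates to isocoumarins, and the mask is needed so that carboxyl activation in step 20 cannot form that isocoumarin.

**Step 18**
Reactants: 22 (3S,6'R)-6,8-bis(benzyloxy)-5-hydroxy-6'-methyl-3',6'-dihydrospiro[isochromane-3,2'-pyran]-1-one; 31 benzyl 2-bromo-4-methoxy-6-[(2-pentyl-1,3-dioxolan-2-yl)methyl]benzoate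
Product: 32 benzyl 2-{[(3S,6'R)-6,8-bis(benzyloxy)-6'-methyl-1-oxo-3',6'-dihydrospiro[isochromane-3,2'-pyran]-5-yl]oxy}-4-methoxy-6-[(2-pentyl-1,3-dioxolan-2-yl)methyl]benzoate
Conditions: CuI (cat.), N,N-dimethylglycine, Cs2CO3, 1,4-dioxane, 90 °C
Reagents that add atoms: none
Why: Ullmann diaryl ether synthesis with ligated monovalent copper, in which the aryl bromide is activated by its ortho ester, the 5-OH is the only free hydroxyl of 22, and carbonate in dioxane is mild enough for the benzyl ester, the ketal and the spiro acylal.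

**Step 19**
Reactants: 32 benzyl 2-{[(3S,6'R)-6,8-bis(benzyloxy)-6'-methyl-1-oxo-3',6'-dihydrospiro[isochromane-3,2'-pyran]-5-yl]oxy}-4-methoxy-6-[(2-pentyl-1,3-dioxolan-2-yl)methyl]benzoate
Product: 33 2-{[(3S,6'R)-6,8-dihydroxy-6'-methyl-1-oxo-3',4',5',6'-tetrahydrospiro[isochromane-3,2'-pyran]-5-yl]oxy}-4-methoxy-6-[(2-pentyl-1,3-dioxolan-2-yl)methyl]benzoic acid
Conditions: H2 (1 atm), Pd/C (10% Pd on carbon), EtOAc, rt; filtrate used at once
Reagents that add atoms: none
Why: Heterogeneous hydrogenation and hydrogenolysis in one operation saturates the ring alkene and cleaves the benzyl ester and both benzyl ethers under neutral conditions that leave the diaryl ether, the ketal and both stereocentres unchanged.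

**Step 20**
Reactants: 33 2-{[(3S,6'R)-6,8-dihydroxy-6'-methyl-1-oxo-3',4',5',6'-tetrahydrospiro[isochromane-3,2'-pyran]-5-yl]oxy}-4-methoxy-6-[(2-pentyl-1,3-dioxolan-2-yl)methyl]benzoic acid
Product: 34 the 1,3-dioxolane ketal of the target at the side-chain ketone (depsidone closed; spiro carbon S, methyl carbon R)
Conditions: DCC, DMAP (cat.), CH2Cl2 (high dilution), 0 °C to rt
Reagents that add atoms: none
Why: Steglich-type lactonisation, the classical depsidone closure, in which the carbodiimide-activated ring A acid is taken by the adjacent 6-OH to form the seven-membered dioxepinone, while the 8-OH is hydrogen-bonded to the lactone carbonyl and cannot reach, and the ketal blocks isocoumarin formation.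

**Step 21**
Reactants: 34 the 1,3-dioxolane ketal of the target
Product: 35 CNP0301127.1 (target; spiro carbon S, methyl-bearing carbon R)
Conditions: pyridinium p-toluenesulfonate (cat.), acetone/H2O, 45 °C
Reagents that add atoms: water, O
Why: Mild acid-catalysed ketal hydrolysis releases the 2-oxoheptyl ketone, and since the spiro acylal is the thermodynamically preferred anomer, any reversible ionisation under these conditions should return the same configuration.

**Compound list**
1 | methyl orsellinate | COC(=O)c1c(C)cc(O)cc1O | starting material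
2 | methyl 4-(benzyloxy)-2-hydroxy-6-methylbenzoate | COC(=O)c1c(C)cc(OCc2ccccc2)cc1O | intermediate
3 | potassium 6-(benzyloxy)-4-hydroxy-3-(methoxycarbonyl)-2-methylphenyl sulfate | COC(=O)c1c(C)c(OS(=O)(=O)[O-])c(OCc2ccccc2)cc1O.[K+] | intermediate (not isolated)
4 | methyl 4-(benzyloxy)-3,6-dihydroxy-2-methylbenzoate | COC(=O)c1c(C)c(O)c(OCc2ccccc2)cc1O | intermediate
5 | methyl 4-(benzyloxy)-6-hydroxy-3-[(4-methoxybenzyl)oxy]-2-methylbenzoate | COC(=O)c1c(C)c(OCc2ccc(OC)cc2)c(OCc2ccccc2)cc1O | intermediate
6 | methyl 4,6-bis(benzyloxy)-3-[(4-methoxybenzyl)oxy]-2-methylbenzoate | COC(=O)c1c(C)c(OCc2ccc(OC)cc2)c(OCc2ccccc2)cc1OCc1ccccc1 | intermediate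
7 | lateral benzyllithium of 6 | COC(=O)c1c(C[Li])c(OCc2ccc(OC)cc2)c(OCc2ccccc2)cc1OCc1ccccc1 | intermediate (not isolated)
8 | methyl 4,6-bis(benzyloxy)-2-(bromomethyl)-3-[(4-methoxybenzyl)oxy]benzoate | COC(=O)c1c(CBr)c(OCc2ccc(OC)cc2)c(OCc2ccccc2)cc1OCc1ccccc1 | intermediate
9 | (R)-1-(furan-2-yl)ethanol | C[C@@H](O)c1ccco1 | starting material
10 | (R)-tert-butyl[1-(furan-2-yl)ethoxy]dimethylsilane | C[C@@H](O[Si](C)(C)C(C)(C)C)c1ccco1 | intermediate
11 | 5-lithio derivative of 10 | C[C@@H](O[Si](C)(C)C(C)(C)C)c1ccc([Li])o1 | intermediate (not isolated)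
12 | 5-(chlorozincio) derivative of 10 | C[C@@H](O[Si](C)(C)C(C)(C)C)c1ccc([Zn]Cl)o1 | intermediate (not isolated)
13 | methyl 4,6-bis(benzyloxy)-2-({5-[(1R)-1-(tert-butyldimethylsilyloxy)ethyl]furan-2-yl}methyl)-3-[(4-methoxybenzyl)oxy]benzoate | C[C@@H](O[Si](C)(C)C(C)(C)C)c1ccc(Cc2c(OCc3ccc(OC)cc3)c(OCc3ccccc3)cc(OCc3ccccc3)c2C(=O)OC)o1 | intermediate
14 | methyl 4,6-bis(benzyloxy)-2-({5-[(1R)-1-hydroxyethyl]furan-2-yl}methyl)-3-[(4-methoxybenzyl)oxy]benzoate | C[C@@H](O)c1ccc(Cc2c(OCc3ccc(OC)cc3)c(OCc3ccccc3)cc(OCc3ccccc3)c2C(=O)OC)o1 | intermediate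
15 | 4,6-bis(benzyloxy)-2-({5-[(1R)-1-hydroxyethyl]furan-2-yl}methyl)-3-[(4-methoxybenzyl)oxy]benzoic acid | C[C@@H](O)c1ccc(Cc2c(OCc3ccc(OC)cc3)c(OCc3ccccc3)cc(OCc3ccccc3)c2C(O)=O)o1 | intermediate (key-step precursor)
16 | 4,6-bis(benzyloxy)-2-{[(6R)-2-hydroxy-6-methyl-5-oxo-5,6-dihydro-2H-pyran-2-yl]methyl}-3-[(4-methoxybenzyl)oxy]benzoic acid (anomer mixture) | C[C@H]1OC(O)(Cc2c(OCc3ccc(OC)cc3)c(OCc3ccccc3)cc(OCc3ccccc3)c2C(O)=O)C=CC1=O | intermediate (not isolated)
17 | (3R,6'R)-6,8-bis(benzyloxy)-5-[(4-methoxybenzyl)oxy]-6'-methylspiro[isochromane-3,2'-pyran]-1,5'(6'H)-dione | c1ccccc1COc1cc(OCc2ccccc2)c2c(c1OCc1ccc(OC)cc1)C[C@]1(C=CC(=O)[C@@H](C)O1)OC2=O | intermediate (key-step product)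
18 | (3R,5'S,6'R)-6,8-bis(benzyloxy)-5'-hydroxy-5-[(4-methoxybenzyl)oxy]-6'-methyl-5',6'-dihydrospiro[isochromane-3,2'-pyran]-1-one | c1ccccc1COc1cc(OCc2ccccc2)c2c(c1OCc1ccc(OC)cc1)C[C@]1(C=C[C@H](O)[C@@H](C)O1)OC2=O | intermediate
19 | (3R,5'R,6'R)-5'-[1-(2-nitrobenzenesulfonyl)hydrazinyl] analogue of 18 | c1ccccc1COc1cc(OCc2ccccc2)c2c(c1OCc1ccc(OC)cc1)C[C@]1(C=C[C@@H](N(N)S(=O)(=O)c3ccccc3[N+](=O)[O-])[C@@H](C)O1)OC2=O | intermediate (not isolated)
20 | (3R,5'R,6'R)-5'-diazenyl analogue of 18 | c1ccccc1COc1cc(OCc2ccccc2)c2c(c1OCc1ccc(OC)cc1)C[C@]1(C=C[C@@H](N=N)[C@@H](C)O1)OC2=O | intermediate (not isolated)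
21 | (3S,6'R)-6,8-bis(benzyloxy)-5-[(4-methoxybenzyl)oxy]-6'-methyl-3',6'-dihydrospiro[isochromane-3,2'-pyran]-1-one | c1ccccc1COc1cc(OCc2ccccc2)c2c(c1OCc1ccc(OC)cc1)C[C@]1(CC=C[C@@H](C)O1)OC2=O | intermediate
22 | (3S,6'R)-6,8-bis(benzyloxy)-5-hydroxy-6'-methyl-3',6'-dihydrospiro[isochromane-3,2'-pyran]-1-one | c1ccccc1COc1cc(OCc2ccccc2)c2c(c1O)C[C@]1(CC=C[C@@H](C)O1)OC2=O | intermediate
23 | 1,3-dibromo-5-methoxybenzene | COc1cc(Br)cc(Br)c1 | starting material
24 | 2,6-dibromo-4-methoxyphenyllithium | COc1cc(Br)c([Li])c(Br)c1 | intermediate (not isolated)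
25 | benzyl 2,6-dibromo-4-methoxybenzoate | COc1cc(Br)c(C(=O)OCc2ccccc2)c(Br)c1 | intermediate
26 | heptan-2-one | CCCCCC(C)=O | starting material
27 | lithium hept-1-en-2-olate | CCCCCC(=C)O[Li] | intermediate (not isolated)
28 | (hept-1-en-2-yloxy)trimethylsilane | CCCCCC(=C)O[Si](C)(C)C | intermediate
29 | tributyl(2-oxoheptyl)stannane | CCCCCC(=O)C[Sn](CCCC)(CCCC)CCCC | intermediate (not isolated)
30 | benzyl 2-bromo-4-methoxy-6-(2-oxoheptyl)benzoate | CCCCCC(=O)Cc1cc(OC)cc(Br)c1C(=O)OCc1ccccc1 | intermediate
31 | benzyl 2-bromo-4-methoxy-6-[(2-pentyl-1,3-dioxolan-2-yl)methyl]benzoate | CCCCCC1(Cc2cc(OC)cc(Br)c2C(=O)OCc2ccccc2)OCCO1 | intermediate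
32 | benzyl 2-{[(3S,6'R)-6,8-bis(benzyloxy)-6'-methyl-1-oxo-3',6'-dihydrospiro[isochromane-3,2'-pyran]-5-yl]oxy}-4-methoxy-6-[(2-pentyl-1,3-dioxolan-2-yl)methyl]benzoate | c1ccccc1COc1cc(OCc2ccccc2)c2c(c1Oc1cc(OC)cc(CC3(CCCCC)OCCO3)c1C(=O)OCc1ccccc1)C[C@]1(CC=C[C@@H](C)O1)OC2=O | intermediate
33 | 2-{[(3S,6'R)-6,8-dihydroxy-6'-methyl-1-oxo-3',4',5',6'-tetrahydrospiro[isochromane-3,2'-pyran]-5-yl]oxy}-4-methoxy-6-[(2-pentyl-1,3-dioxolan-2-yl)methyl]benzoic acid | Oc1cc(O)c2c(c1Oc1cc(OC)cc(CC3(CCCCC)OCCO3)c1C(O)=O)C[C@]1(CCC[C@@H](C)O1)OC2=O | intermediate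
34 | 1,3-dioxolane ketal of the target at the side-chain ketone | CCCCCC4(OCCO4)Cc1cc(OC)cc2c1C(=O)Oc1cc(O)c3c(c1O2)C[C@]1(CCC[C@@H](C)O1)OC3=O | intermediate
35 | CNP0301127.1 | CCCCCC(=O)Cc1cc(OC)cc2c1C(=O)Oc1cc(O)c3c(c1O2)C[C@]1(CCC[C@@H](C)O1)OC3=O | target

**Count**
Total steps: 21. Longest linear sequence: 16 (steps 1–5, 7–13, 18–21).

**Steps most likely to fail**

Step 10. The oxocarbenium ion may lose a proton to an enol ether or isocoumarin instead of being captured by the hindered acid, or the peracid may over-oxidise the substrate. The fallback separates dearomatisation from ring closure. It sets out from ester 14: Clauson-Kaas-type oxidation (Br2, MeOH, Na2CO3, −40 °C) should give the base-stable bis-ketal methyl 4,6-bis(benzyloxy)-2-({5-[(1R)-1-hydroxyethyl]-2,5-dimethoxy-2,5-dihydrofuran-2-yl}methyl)-3-[(4-methoxybenzyl)oxy]benzoate F1. Saponification (KOH, DMSO/H2O, 80 °C) then gives the corresponding benzoic acid F2. Camphorsulfonic acid with molecular sieves in CH2Cl2 should exchange both methoxy groups for the carbinol and carboxyl oxygens with release of the ketone, coming back to the route at 17.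

Step 18. C–O coupling of a phenol flanked on both sides may be slow, and long heating with carbonate may open the acylal by β-elimination from the benzylic position. The fallback inverts the polarity of ring A. It sets out from 31: Miyaura borylation (B2pin2, PdCl2(dppf), KOAc, dioxane, 85 °C) should give benzyl 4-methoxy-2-[(2-pentyl-1,3-dioxolan-2-yl)methyl]-6-(4,4,5,5-tetramethyl-1,3,2-dioxaborolan-2-yl)benzoate F3. Chan–Lam etherification of F3 with phenol 22 (Cu(OAc)2, pyridine, 4 Å molecular sieves, CH2Cl2, air, rt) comes back to the route at 32.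

Step 5. The lateral anion may dimerise oxidatively, be brominated twice or condense with the ester, and the benzylic bromide may lactonise on storage. The fallback makes the toluate the nucleophile and the furan the electrophile. It sets out from 10 and 6: lithiation of 10 (n-BuLi) and quenching of 11 with BrCCl2CCl2Br should give (R)-[1-(5-bromofuran-2-yl)ethoxy](tert-butyl)dimethylsilane F4. Anion 7, made from 6 as in step 5, is transmetalated with ZnCl2 to the benzylic zinc chloride F5. Negishi coupling of F5 with F4 (Pd(PPh3)4, THF, 45 °C) comes back to the route at 13, bypassing 8.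

**Further compounds**
F1 | step 10 | methyl 4,6-bis(benzyloxy)-2-({5-[(1R)-1-hydroxyethyl]-2,5-dimethoxy-2,5-dihydrofuran-2-yl}methyl)-3-[(4-methoxybenzyl)oxy]benzoate (diastereomer mixture at the ketal carbons) | C[C@@H](O)C1(OC)C=CC(OC)(Cc2c(OCc3ccc(OC)cc3)c(OCc3ccccc3)cc(OCc3ccccc3)c2C(=O)OC)O1
F2 | step 10 | 4,6-bis(benzyloxy)-2-({5-[(1R)-1-hydroxyethyl]-2,5-dimethoxy-2,5-dihydrofuran-2-yl}methyl)-3-[(4-methoxybenzyl)oxy]benzoic acid | C[C@@H](O)C1(OC)C=CC(OC)(Cc2c(OCc3ccc(OC)cc3)c(OCc3ccccc3)cc(OCc3ccccc3)c2C(O)=O)O1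
F3 | step 18 | benzyl 4-methoxy-2-[(2-pentyl-1,3-dioxolan-2-yl)methyl]-6-(4,4,5,5-tetramethyl-1,3,2-dioxaborolan-2-yl)benzoate | CCCCCC1(Cc2cc(OC)cc(B3OC(C)(C)C(C)(C)O3)c2C(=O)OCc2ccccc2)OCCO1
F4 | step 5 | (R)-[1-(5-bromofuran-2-yl)ethoxy](tert-butyl)dimethylsilane | C[C@@H](O[Si](C)(C)C(C)(C)C)c1ccc(Br)o1
F5 | step 5 | benzylic zinc chloride of 6 | COC(=O)c1c(C[Zn]Cl)c(OCc2ccc(OC)cc2)c(OCc2ccccc2)cc1OCc1ccccc1
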